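Atoms are numbered along the target SMILES (C1 methylene; ring A C2–C7; ring B C7–C12). Everything rests on cutting C6–C7. The gem-dimethyl carbon C6 and the carbonyl-level C2 both sit on spiro C7. Ring A is therefore read as a 2,2-dimethylcyclopentanol (carbinol C2) hung on the β-carbon C7 of a ring B cyclohexenone. One iminium-catalysed 1,2-shift moves C6 from C2 to C7. It joins the two most crowded carbons, widens the five-membered ring to ring A, sets the spiro centre and leaves unequal ketones at C2 and C11. Precursor 12 is a 6-methylcyclohex-2-enone whose β-carbon bears a (1R,3R)-1-hydroxy-2,2-dimethyl-3-silyloxycyclopentyl group. Bromides, carbinol and methylene grow from these handles.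

Key step: step 7

The route is written for the pseudo-enantiomer of the cinchona amine that covers the Si face of C7 in iminium ion 13.

In this numbering the target is (5S,7R,10R,11R).

Step 1
Reactants: 1 2,2-dimethylcyclopentane-1,3-dione
Product: 2 (R)-3-hydroxy-2,2-dimethylcyclopentan-1-one
Conditions: (S)-Me-CBS [(3aS)-1-methyl-3,3-diphenyltetrahydro-3H-pyrrolo[1,2-c][1,3,2]oxazaborole, 10 mol %], BH3·SMe2 (0.6 equiv), THF, −30 °C; aqueous work-up
Reagents that add atoms: none
Why: Corey–Bakshi–Shibata reduction desymmetrises the dione: the quaternary carbon (future C6) plays the large and the ring CH2 the small flank, so the (S)-catalyst should give the (R)-carbinol (future C5), and the sub-stoichiometric borane holds back diol formation.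

Step 2
Reactants: 2 (R)-3-hydroxy-2,2-dimethylcyclopentan-1-one
Product: 3 (R)-3-(tert-butyldimethylsilyloxy)-2,2-dimethylcyclopentan-1-one
Conditions: TBSCl, imidazole, DMF, 40 °C
Reagents that add atoms: tert-butyldimethylsilyl chloride CC(C)(C)[Si](C)(C)Cl
Why: Standard silyl ether formation leaves C5 untouched, and the bulky group later shields one face of the ketone and withstands organolithium, amide base, hydride and buffered acid.

Step 3
Reactants: 4 cyclohexane-1,3-dione
Product: 5 3-bromocyclohex-2-en-1-one
Conditions: (COBr)2, DMF (cat.), CH2Cl2, 0 °C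
Reagents that add atoms: oxalyl bromide O=C(Br)C(=O)Br
Why: Vilsmeier-type deoxybromination of the vinylogous acid gives the β-bromoenone, and the symmetry of the dione allows only one product.

Step 4
Reactants: 5 3-bromocyclohex-2-en-1-one
Product: 6 7-bromo-1,4-dioxaspiro[4.5]dec-6-ene
Conditions: Me3SiOCH2CH2OSiMe3, Me3SiOTf (5 mol %), CH2Cl2, −78 → −20 °C
Reagents that add atoms: 1,2-bis(trimethylsilyloxy)ethane C[Si](C)(C)OCCO[Si](C)(C)C
Why: Noyori ketalisation under aprotic, cold conditions masks the ketone before lithiation without moving the double bond or displacing the vinylic bromide.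

Step 5
Reactants: 6 7-bromo-1,4-dioxaspiro[4.5]dec-6-ene; 3 (R)-3-(tert-butyldimethylsilyloxy)-2,2-dimethylcyclopentan-1-one
Product: 9 3-[(1R,3R)-3-(tert-butyldimethylsilyloxy)-1-hydroxy-2,2-dimethylcyclopentyl]cyclohex-2-en-1-one, via vinyllithium 7 (not isolated), via ketal carbinol 8 (not isolated)
Conditions: t-BuLi (2 equiv), Et2O–THF, −78 °C; 3, −78 → −20 °C; then 0.5 M aq. HCl, THF, 0 °C
Reagents that add atoms: water O
Why: Bromine–lithium exchange gives 7, a β-acylvinyl anion equivalent, whose 1,2-addition to ketone 3 occurs on the face away from the silyloxy group and so sets C2 as (R) with O–H cis to the silyl ether, after which the allylic ketal of 8 hydrolyses under acid too mild for the silyl ether.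

Step 6
Reactants: 9 3-[(1R,3R)-3-(tert-butyldimethylsilyloxy)-1-hydroxy-2,2-dimethylcyclopentyl]cyclohex-2-en-1-one; 10 iodomethane
Product: 12 (6RS)-3-[(1R,3R)-3-(tert-butyldimethylsilyloxy)-1-hydroxy-2,2-dimethylcyclopentyl]-6-methylcyclohex-2-en-1-one, via dilithio dienolate 11 (not isolated)
Conditions: LiN(iPr)2 (2.2 equiv), THF, −78 °C; MeI, −78 → −30 °C; then H2O
Reagents that add atoms: iodomethane CI
Why: Kinetic enolate alkylation: the base takes the carbinol proton and then the α′-proton at C10, and the cross-conjugated dienolate 11 is C-methylated while the hindered tertiary alkoxide stays inert in the cold; C10 forms without control, which is harmless because it equilibrates in step 7 and becomes sp2 in step 9.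

Step 7
Reactants: 12 (6RS)-3-[(1R,3R)-3-(tert-butyldimethylsilyloxy)-1-hydroxy-2,2-dimethylcyclopentyl]-6-methylcyclohex-2-en-1-one
Product: 15 (4R,6S,9R)-4-(tert-butyldimethylsilyloxy)-5,5,9-trimethylspiro[5.5]undecane-1,8-dione, via iminium ion 13 (not isolated), via spiro enamine 14 (not isolated)
Conditions: 9-amino-9-deoxy-epi-quinine or 9-amino-9-deoxy-epi-quinidine (the matched pseudo-enantiomer, 20 mol %), CF3CO2H (40 mol %), toluene, 60 → 90 °C
Reagents that add atoms: none
Why: Proposed new method: the primary amine condenses with the C11 ketone to iminium ion 13, whose β-carbon C7 is electrophilic enough for the C2–C6 σ-bond, pushed by the carbinol oxygen, to swing onto it (semipinacol-type 1,2-shift); this leaves the C2 ketone and enamine 14, whose hydrolysis gives the C11 ketone and returns the amine. The closest known reaction type is the amine-catalysed asymmetric vinylogous α-ketol rearrangement of 3-(1-hydroxycyclobutyl)enones, so the extension is one ring size: less strain is released, hence the stronger acid and the heat, but the change stays downhill because enone plus carbinol become two ketones and a cyclopentane becomes a chair, while the cationic π-system next to C2 disfavours ionisation and dehydration of the carbinol. Ring A closes by ring expansion, C7 being inserted into the C2–C6 bond of the five-membered ring. The new centre C7 requires C6 on its Re face; since C2 is stereogenic and only C6 may move, that face belongs to the C2–C7 rotamer with C3H2 beside the vinylic C12–H and the O–H beside C8H2, which has the lower allylic strain, and the amine is chosen so that its quinoline and protonated quinuclidine cover the Si face, so that substrate and catalyst reinforce each other while trifluoroacetate takes the carbinol proton. The step needs migration of C6 and not of C3, which the substrate secures because the fully substituted C6 bears developing positive charge better and its departure relieves the crowding around C2. C10 equilibrates through enamine 14 to the equatorial (10R)-methyl epimer, so both epimers of 12 converge on 15.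

Step 8
Reactants: 15 (4R,6S,9R)-4-(tert-butyldimethylsilyloxy)-5,5,9-trimethylspiro[5.5]undecane-1,8-dione
Product: 16 (4R,6S,8S,9R)-4-(tert-butyldimethylsilyloxy)-8-hydroxy-5,5,9-trimethylspiro[5.5]undecan-1-one
Conditions: LiBH(s-Bu)3 (1.1 equiv), THF, −78 °C; then H2O
Reagents that add atoms: none
Why: Sterically governed hydride reduction: the bulky borohydride ignores the C2 ketone, which is walled in by C7 and C6, and reaches C11 along the equatorial path because the axial path is blocked by the axial C2, giving the axial (11S)-alcohol cis to the equatorial C10 methyl.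

Step 9
Reactants: 16 (4R,6S,8S,9R)-4-(tert-butyldimethylsilyloxy)-8-hydroxy-5,5,9-trimethylspiro[5.5]undecan-1-one
Product: 18 (4R,6S)-4-(tert-butyldimethylsilyloxy)-5,5,9-trimethylspiro[5.5]undec-8-en-1-one, via axial mesylate 17 (not isolated)
Conditions: MsCl, Et3N, CH2Cl2, 0 °C; solvent exchange; DBU, toluene, 100 °C
Reagents that add atoms: none
Why: Mesylation and E2 elimination: in 17 the axial leaving group is antiperiplanar to the axial C10–H and C12–H, and loss of the tertiary, open C10–H (Zaitsev rule) is preferred over the C12–H that lies under the gem-dimethyl group, so C10=C11 results; any lactol between C11–OH and C2 reopens as the free alcohol is consumed.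

Step 10
Reactants: 18 (4R,6S)-4-(tert-butyldimethylsilyloxy)-5,5,9-trimethylspiro[5.5]undec-8-en-1-one
Product: 19 (4R,6S)-4-hydroxy-5,5,9-trimethylspiro[5.5]undec-8-en-1-one
Conditions: HF·pyridine, THF, 0 °C → rt
Reagents that add atoms: none
Why: Fluoride-driven cleavage of the Si–O bond frees the C5 alcohol with retention and touches neither the ketone nor the alkene.

Step 11
Reactants: 19 (4R,6S)-4-hydroxy-5,5,9-trimethylspiro[5.5]undec-8-en-1-one
Product: 20 (4S,6S)-4-bromo-5,5,9-trimethylspiro[5.5]undec-8-en-1-one
Conditions: CBr4, PPh3, 2,6-lutidine, toluene, 70 °C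
Reagents that add atoms: carbon tetrabromide BrC(Br)(Br)Br
Why: Appel reaction: the oxyphosphonium salt reacts through the chair with the C5–O bond axial, and bromide enters along the equatorial line in an SN2 displacement with inversion, turning (5R)-OH into the equatorial (5S)-Br, a slow but known type of substitution next to a gem-dimethyl carbon in a neutral medium that spares alkene and ketone.

Step 12
Reactants: 20 (4S,6S)-4-bromo-5,5,9-trimethylspiro[5.5]undec-8-en-1-one
Product: 22 (4S,6S,8R,9R)-4,8-dibromo-9-hydroxy-5,5,9-trimethylspiro[5.5]undecan-1-one, via bromonium ion 21 (not isolated)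
Conditions: NBS, acetone–H2O (4:1), 0 °C, dark
Reagents that add atoms: N-bromosuccinimide O=C1CCC(=O)N1Br; water O
Why: Halohydrin formation: Br+ reaches C10=C11 from the face anti to the axial C2 carbonyl carbon (the face of C6), and water, guided by a hydrogen bond to the C2 carbonyl oxygen, opens 21 at the tertiary C10 from the C2 face, giving the trans C10–OH/C11–Br pair that settles diequatorial with the (10R,11R) configuration.

Step 13
Reactants: 22 (4S,6S,8R,9R)-4,8-dibromo-9-hydroxy-5,5,9-trimethylspiro[5.5]undecan-1-one
Product: 23 (2R,3R,6R,8S)-2,8-dibromo-3,7,7-trimethyl-11-methylidenespiro[5.5]undecan-3-ol (target)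
Conditions: Cp2TiMe2 (4 equiv), toluene–THF, 70 °C, dark; aq. NaHCO3 work-up
Reagents that add atoms: dimethyltitanocene C[Ti+2]C.[cH-]1cccc1.[cH-]1cccc1
Why: Petasis methylenation: the thermally formed Cp2Ti=CH2 is small and non-basic enough for the ketone next to C7, the C10–OH is masked in the flask as a titanium alkoxide, and the diequatorial bromohydrin cannot align for epoxide closure.

Compound list
1 | 2,2-dimethylcyclopentane-1,3-dione | CC1(C)C(=O)CCC1=O | starting material
2 | (R)-3-hydroxy-2,2-dimethylcyclopentan-1-one | O=C1CC[C@@H](O)C1(C)C | intermediate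
3 | (R)-3-(tert-butyldimethylsilyloxy)-2,2-dimethylcyclopentan-1-one | O=C1CC[C@@H](O[Si](C)(C)C(C)(C)C)C1(C)C | intermediate
4 | cyclohexane-1,3-dione | O=C1CCCC(=O)C1 | starting material
5 | 3-bromocyclohex-2-en-1-one | O=C1C=C(Br)CCC1 | intermediate
6 | 7-bromo-1,4-dioxaspiro[4.5]dec-6-ene | BrC1=CC2(CCC1)OCCO2 | intermediate
7 | (1,4-dioxaspiro[4.5]dec-6-en-7-yl)lithium | [Li]C1=CC2(CCC1)OCCO2 | intermediate
8 | (1R,3R)-3-(tert-butyldimethylsilyloxy)-1-(1,4-dioxaspiro[4.5]dec-6-en-7-yl)-2,2-dimethylcyclopentan-1-ol | O1CCOC12CCCC(=C2)[C@]1(O)CC[C@@H](O[Si](C)(C)C(C)(C)C)C1(C)C | intermediate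
9 | 3-[(1R,3R)-3-(tert-butyldimethylsilyloxy)-1-hydroxy-2,2-dimethylcyclopentyl]cyclohex-2-en-1-one | O=C1C=C(CCC1)[C@]1(O)CC[C@@H](O[Si](C)(C)C(C)(C)C)C1(C)C | intermediate
10 | iodomethane | CI | starting material
11 | dilithium alkoxide–cross-conjugated dienolate of 9 | [Li]OC1=CCCC(=C1)[C@]1(O[Li])CC[C@@H](O[Si](C)(C)C(C)(C)C)C1(C)C | intermediate
12 | (6RS)-3-[(1R,3R)-3-(tert-butyldimethylsilyloxy)-1-hydroxy-2,2-dimethylcyclopentyl]-6-methylcyclohex-2-en-1-one (both C10 epimers) | CC1CCC(=CC1=O)[C@]1(O)CC[C@@H](O[Si](C)(C)C(C)(C)C)C1(C)C | intermediate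
13 | iminium ion of 12 and the cinchona amine (cation; amine drawn without its configuration here and in 14) | CC1CCC(=CC1=[NH+]C(C1CC2CCN1CC2C=C)c1ccnc2ccc(OC)cc12)[C@]1(O)CC[C@@H](O[Si](C)(C)C(C)(C)C)C1(C)C | intermediate
14 | spiro keto enamine formed by the shift (C2 ketone, C11=C12 enamine) | O=C1CC[C@@H](O[Si](C)(C)C(C)(C)C)C(C)(C)[C@@]12CCC(C)C(NC(C3CC4CCN3CC4C=C)c3ccnc4ccc(OC)cc34)=C2 | intermediate
15 | (4R,6S,9R)-4-(tert-butyldimethylsilyloxy)-5,5,9-trimethylspiro[5.5]undecane-1,8-dione | O=C1CC[C@@H](O[Si](C)(C)C(C)(C)C)C(C)(C)[C@@]12CC[C@@H](C)C(=O)C2 | intermediate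
16 | (4R,6S,8S,9R)-4-(tert-butyldimethylsilyloxy)-8-hydroxy-5,5,9-trimethylspiro[5.5]undecan-1-one | O=C1CC[C@@H](O[Si](C)(C)C(C)(C)C)C(C)(C)[C@@]12CC[C@@H](C)[C@@H](O)C2 | intermediate
17 | 8-methanesulfonate of 16 | O=C1CC[C@@H](O[Si](C)(C)C(C)(C)C)C(C)(C)[C@@]12CC[C@@H](C)[C@@H](OS(C)(=O)=O)C2 | intermediate
18 | (4R,6S)-4-(tert-butyldimethylsilyloxy)-5,5,9-trimethylspiro[5.5]undec-8-en-1-one | O=C1CC[C@@H](O[Si](C)(C)C(C)(C)C)C(C)(C)[C@@]12CCC(C)=CC2 | intermediate
19 | (4R,6S)-4-hydroxy-5,5,9-trimethylspiro[5.5]undec-8-en-1-one | O=C1CC[C@@H](O)C(C)(C)[C@@]12CCC(C)=CC2 | intermediate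
20 | (4S,6S)-4-bromo-5,5,9-trimethylspiro[5.5]undec-8-en-1-one | O=C1CC[C@H](Br)C(C)(C)[C@@]12CCC(C)=CC2 | intermediate
21 | C10–C11 bromonium ion of 20, bromine on the face of C6 (cation) | O=C1CC[C@H](Br)C(C)(C)[C@@]12CC[C@]3(C)[Br+][C@@H]3C2 | intermediate
22 | (4S,6S,8R,9R)-4,8-dibromo-9-hydroxy-5,5,9-trimethylspiro[5.5]undecan-1-one | O=C1CC[C@H](Br)C(C)(C)[C@@]12CC[C@@](C)(O)[C@H](Br)C2 | intermediate
23 | (2R,3R,6R,8S)-2,8-dibromo-3,7,7-trimethyl-11-methylidenespiro[5.5]undecan-3-ol | C=C1CC[C@H](Br)C(C)(C)[C@@]12CC[C@@](C)(O)[C@H](Br)C2 | target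

Total step count: 13. Longest linear sequence: 11 steps (1, 2, 5–13; the branch 3, 4, 5–13 is equally long).

Steps most likely to fail

**Step 7.**
- The shift may be too slow because little ring strain is released.
- Iminium formation at the α′-methylated ketone may lag.
- C3 may migrate in place of C6.
- A hydrogen-bonded rotamer with the O–H on the C12 side may compete and erode the facial selectivity at C7.

The fallback sets out from 12 and supplies the missing driving force as oxirane strain.
- Weitz–Scheffer epoxidation (H2O2, NaOH, MeOH, 0 °C) should add hydroperoxide to C7 anti to C6 in the low-strain rotamer. This gives the 7,12-epoxy ketone F1 with the oxirane on the Si face. An epimeric oxirane would be removed here.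
- BF3·OEt2 (CH2Cl2, −78 °C) then triggers the known semipinacol rearrangement of a 2,3-epoxy alcohol. C6 migrates anti to the breaking C7–O bond and gives the 12-hydroxy diketone F2.
- Ac2O, DMAP and pyridine give the 12-acetoxy diketone F3.
- SmI2 (THF–MeOH, −78 °C) removes the α-acetoxy group next to C11.
- The route is rejoined at 15.

**Step 11.** Substitution at the neopentyl C5 may lose out to E2 loss of a C4 proton, to a 1,2-methyl shift from C6, or to simple lack of reaction.

The fallback sets out from 19 and separates activation from displacement.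
- Tf2O and pyridine (CH2Cl2, −20 °C) give the C5 triflate F4.
- F4 is displaced cold by the unsolvated bromide of Bu4NBr (toluene, 0 °C → rt) with inversion.
- The route is rejoined at 20.

**Step 12.**
- Facial selectivity may be poor, because trans-diaxial opening from the other face competes.
- Water may attack at C11.

The fallback sets out from 20 and replaces outside water by the inside oxygen.
- 2,4,4,6-Tetrabromocyclohexa-2,5-dienone is used in CH2Cl2 with only two equivalents of MeOH (−40 °C). The C2 carbonyl oxygen then opens the bromonium ion at C10 from its own face, and methanol caps the oxocarbenium ion. This gives the bridged bromo methyl ketal F5.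
- Pyridinium tosylate in wet acetone hydrolyses the ketal.
- The route is rejoined at 22.

Further compounds
F1 | step 7 | (1S,6S)-6-[(1S,3R)-3-(tert-butyldimethylsilyloxy)-1-hydroxy-2,2-dimethylcyclopentyl]-3-methyl-7-oxabicyclo[4.1.0]heptan-2-one (7,12-epoxy ketone, both C10 epimers) | CC1CC[C@@]2(O[C@@H]2C1=O)[C@]1(O)CC[C@@H](O[Si](C)(C)C(C)(C)C)C1(C)C
F2 | step 7 | (4R,6R,7S)-4-(tert-butyldimethylsilyloxy)-7-hydroxy-5,5,9-trimethylspiro[5.5]undecane-1,8-dione (12-hydroxy diketone) | O=C1CC[C@@H](O[Si](C)(C)C(C)(C)C)C(C)(C)[C@@]12CCC(C)C(=O)[C@H]2O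
F3 | step 7 | (4R,6R,7S)-7-acetoxy-4-(tert-butyldimethylsilyloxy)-5,5,9-trimethylspiro[5.5]undecane-1,8-dione (12-acetoxy diketone) | O=C1CC[C@@H](O[Si](C)(C)C(C)(C)C)C(C)(C)[C@@]12CCC(C)C(=O)[C@H]2OC(C)=O
F4 | step 11 | (4R,6S)-5,5,9-trimethyl-1-oxospiro[5.5]undec-8-en-4-yl trifluoromethanesulfonate (C5 triflate) | O=C1CC[C@@H](OS(=O)(=O)C(F)(F)F)C(C)(C)[C@@]12CCC(C)=CC2
F5 | step 12 | bridged bromo methyl ketal: C2(OMe)–O–C10 bridge across ring B (2-oxabicyclo[2.2.2]octane core), bromine at C5 and C11, methoxy group on the C12 side | CO[C@]12CC[C@H](Br)C(C)(C)[C@@]13CC[C@@](C)(O2)[C@H](Br)C3
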